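**Assumption:** decalin compounds carry eremophilane numbering (C3 carbinol, C4 and C5 methyl-bearing carbons, C7 isopropylidene carbon, C8 ketone, C9 carbinol, C10 ring-fusion CH; β is the face of the C5 methyl). Grignard solutions that supply skeletal carbon are counted as starting materials.

## Retrosynthetic overview
1. The last bond made is the C3–O ester, by site-selective acylation of the 3,9-diol with the C13 trienoic acid.
2. In the diol, the C7 isopropylidene comes from acetone aldol and dehydration, and C9–OH from a Rubottom oxidation. One dissolving-metal reduction of a Δ9-ene-3,8-dione sets both C10–H (trans) and C3–OH (equatorial).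
3. Key disconnection: ring A (C3=O, C4–Me next to quaternary C5) comes from a 1-vinylcyclopentanol by a 1,2-shift of C5 from C3 to C4, a HAT-triggered semipinacol ring expansion.
4. Ring order: the bought cyclopentanedione ring comes first, ring B is annulated onto it (Michael, then proline aldol, which sets C5), and the five-membered ring is then enlarged to ring A.
5. The acid comes from a Heck reaction with acrylic acid (2E), Zr-catalysed methylalumination and iodination (4E), Negishi ethynylation, and hydroalumination of hept-1-yne (6E).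

## Route

**Step 1**
Reactants: 1 2-methylcyclopentane-1,3-dione; 2 but-3-en-2-one
Product: 3 2-methyl-2-(3-oxobutyl)cyclopentane-1,3-dione
Conditions: H2O, AcOH (cat.), 70 °C
Reagents that add atoms: none
Why: Michael addition of the acidic 1,3-dione to the vinyl ketone builds the quaternary carbon as a prochiral centre, so no stereocentre is set yet.

**Step 2**
Reactants: 3 2-methyl-2-(3-oxobutyl)cyclopentane-1,3-dione
Product: 5 (7aS)-7a-methyl-2,3,7,7a-tetrahydro-1H-indene-1,5(6H)-dione, via Hajos ketol 4 (not isolated)
Conditions: (S)-proline (3 mol %), DMF, 16 °C; then H2SO4 (cat.), 95 °C; recrystallise to >99% ee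
Reagents that add atoms: none
Why: The Hajos–Parrish–Eder–Sauer–Wiechert enamine aldol distinguishes the two enantiotopic ring ketones and fixes the quaternary carbon (future C5) as S, and acid then dehydrates the ketol to the enone.

**Step 3**
Reactants: 5 (7aS)-7a-methyl-2,3,7,7a-tetrahydro-1H-indene-1,5(6H)-dione; 6 vinylmagnesium bromide
Product: 7 (1R,7aS)-1-ethenyl-1-hydroxy-7a-methyl-1,2,3,6,7,7a-hexahydro-5H-inden-5-one
Conditions: 6 (1.1 equiv), LaCl3·2LiCl (30 mol %), THF, −78 °C; then H2O
Reagents that add atoms: none
Why: In this lanthanide-promoted Grignard 1,2-addition the non-conjugated cyclopentanone is the more electrophilic carbonyl (the same preference borohydride shows on this dione), and attack anti to the angular methyl puts vinyl on the α face and OH on the β face.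

**Step 4**
Reactants: 7 (1R,7aS)-1-ethenyl-1-hydroxy-7a-methyl-1,2,3,6,7,7a-hexahydro-5H-inden-5-one
Product: 8 (4aR,5R)-4a,5-dimethyl-4,4a,7,8-tetrahydronaphthalene-2,6(3H,5H)-dione
Conditions: Co(II) salen (3,5-di-tBu-salicylidene, tetramethylethylenediamine backbone, 5 mol %), N-fluoro-2,4,6-trimethylpyridinium triflate (1.2 equiv), PhSiH3 (1.2 equiv), PhCF3, 0 °C to rt
Reagents that add atoms: none
Why: Proposed new method: a cobalt-hydride HAT/radical–polar-crossover protio-semipinacol ring enlargement of an unstrained 1-vinylcyclopentanol, in which Co(III)–H gives H• only to the terminal vinyl carbon (the β,β-disubstituted enone is electron-poor and hindered), the C4 radical is captured and oxidised to a secondary alkylcobalt(IV) whose very large Co(salen) group sits anti to the bulkiest C3 substituent (quaternary C5), and so the electron-rich C3–C5 σ bond, rather than C2 or the oxygen (epoxide closure), displaces cobalt with inversion while O–H becomes C3=O, driven by C=O formation and relief of five-ring strain, forming the C4–C5 bond and ring A with retention at C5 and with the new C4 methyl in the exo rotamer, which ends equatorial (4β, cis to the C5 methyl, also the epimer favoured by enolisation); the closest known reaction types are Co-catalysed HAT-initiated semipinacol shifts of 1,1-disubstituted tertiary allylic alcohols and acid- or halonium-induced expansions of vinylcyclobutanols, neither shown for a monosubstituted vinyl group on an unstrained ring with migration of a quaternary carbon.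

**Step 5**
Reactants: 8 (4aR,5R)-4a,5-dimethyl-4,4a,7,8-tetrahydronaphthalene-2,6(3H,5H)-dione
Product: 10 3α,8-bis(triethylsilyloxy)-11,12,13-trinor-10αH-eremophil-8-ene (trans-decalin), via dilithium enolate alkoxide 9 (not isolated)
Conditions: Li (excess), t-BuOH (2.0 equiv), NH3/THF, −78 to −33 °C; isoprene; evaporate NH3; TESCl, Et3N, THF, 0 °C
Reagents that add atoms: chlorotriethylsilane CC[Si](CC)(CC)Cl
Why: In this dissolving-metal (Birch-type) reduction, axial protonation of the enone radical anion at C10 gives the trans-decalin enolate regiospecifically at C8=C9, the C3 ketyl goes to the more stable equatorial 3α alkoxide (trans-diequatorial with the C4 methyl), and silylation caps both oxygens.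

**Step 6**
Reactants: 10 3α,8-bis(triethylsilyloxy)-11,12,13-trinor-10αH-eremophil-8-ene
Product: 12 3α,9α-bis(triethylsilyloxy)-11,12,13-trinor-10αH-eremophilan-8-one, via silyloxy epoxide 11 (not isolated)
Conditions: mCPBA (1.05 equiv), CH2Cl2, −20 to 0 °C
Reagents that add atoms: 3-chloroperbenzoic acid O=C(OO)c1cccc(Cl)c1
Why: In this Rubottom oxidation the enol ether is epoxidised on the α face, anti to the axial C5 methyl that is 1,3 to C9, and the epoxide opens with silyl migration to the equatorial 9α-silyloxy ketone.

**Step 7**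
Reactants: 12 3α,9α-bis(triethylsilyloxy)-11,12,13-trinor-10αH-eremophilan-8-one; 13 acetone
Product: 15 11-hydroxy-3α,9α-bis(triethylsilyloxy)-10αH-eremophilan-8-one (7α side chain), via lithium enolate 14 (not isolated)
Conditions: LDA (1.1 equiv), THF, −78 °C; ZnCl2 (additive), 13 (5 equiv), −78 °C; AcOH quench at −78 °C
Reagents that add atoms: none
Why: In this directed aldol addition LDA removes the unhindered C7 proton (C9–H is tertiary and shielded by OTES), zinc chelation holds the aldolate against retro-aldol, and the C7 centre (drawn equatorial) is erased in step 8.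

**Step 8**
Reactants: 15 11-hydroxy-3α,9α-bis(triethylsilyloxy)-10αH-eremophilan-8-one
Product: 16 (3R,4R,5R,9S,10R)-3α,9α-dihydroxy-10αH-eremophil-7(11)-en-8-one
Conditions: p-TsOH·H2O (20 mol %), benzene, 70 °C, Ar
Reagents that add atoms: none
Why: Acid-catalysed E1 dehydration of the tertiary aldol gives the tetrasubstituted conjugated isopropylidene ketone (the thermodynamic isomer), the water released cleaves both TES ethers, and the equatorial 9α-OH is the stable ketol epimer.

**Step 9**
Reactants: 17 hept-1-yne
Product: 19 (E)-1-iodohept-1-ene, via heptenyl diisobutylalane 18 (not isolated)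
Conditions: DIBAL-H (1.0 equiv), hexane, 50 °C; then I2, THF, −50 °C to rt
Reagents that add atoms: iodine II
Why: Zweifel syn-hydroalumination puts aluminium on the terminal carbon, and iodinolysis with retention sets the future 6E alkene.

**Step 10**
Reactants: 19 (E)-1-iodohept-1-ene; 20 ethynylmagnesium bromide
Product: 22 (E)-non-3-en-1-yne, via ethynylzinc bromide 21 (not isolated)
Conditions: 20, ZnBr2, THF, 0 °C; then 19, Pd(PPh3)4 (3 mol %), rt
Reagents that add atoms: none
Why: Negishi sp2–sp coupling of the zinc acetylide proceeds with full retention of the E alkene and gives the free terminal enyne directly.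

**Step 11**
Reactants: 22 (E)-non-3-en-1-yne
Product: 24 (1E,3E)-1-iodo-2-methylnona-1,3-diene, via dienyl dimethylalane 23 (not isolated)
Conditions: Me3Al (2 equiv), Cp2ZrCl2 (25 mol %), CH2Cl2, 0 °C to rt; then I2, THF, −30 °C
Reagents that add atoms: trimethylaluminium C[Al](C)C; iodine II
Why: Negishi zirconium-catalysed syn-methylalumination puts methyl on the internal carbon and aluminium on the terminal carbon, and iodinolysis with retention sets the future 4E trisubstituted alkene.

**Step 12**
Reactants: 24 (1E,3E)-1-iodo-2-methylnona-1,3-diene; 25 acrylic acid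
Product: 26 (2E,4E,6E)-5-methyldodeca-2,4,6-trienoic acid
Conditions: Pd(OAc)2 (5 mol %), Bu4NCl, Et3N (2.5 equiv), DMF, 40 °C
Reagents that add atoms: none
Why: In this Mizoroki–Heck reaction under Jeffery conditions, syn insertion and syn β-hydride elimination give the 2E acid while the dienyl geometry is retained.

**Step 13**
Reactants: 16 (3R,4R,5R,9S,10R)-3α,9α-dihydroxy-10αH-eremophil-7(11)-en-8-one; 26 (2E,4E,6E)-5-methyldodeca-2,4,6-trienoic acid
Product: 28 (3R,4R,5R,9S,10R)-9-hydroxy-8-oxoeremophil-7(11)-en-3-yl (2E,4E,6E)-5-methyldodeca-2,4,6-trienoate, via Yamaguchi mixed anhydride 27 (not isolated)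
Conditions: 26 (1.0 equiv), 2,4,6-trichlorobenzoyl chloride (1.05 equiv), Et3N, toluene, rt; then 16, DMAP (1.2 equiv), 0 °C
Reagents that add atoms: none
Why: In this Yamaguchi esterification C3–OH is an ordinary equatorial carbinol, whereas the ketol C9–OH is deactivated by its hydrogen bond to C8=O, by the inductive pull of that carbonyl and by the peri C1 methylene, so one equivalent of acyl donor goes to C3 and no stereocentre is touched.

## Compound list
1 | 2-methylcyclopentane-1,3-dione | CC1C(=O)CCC1=O | starting material
2 | but-3-en-2-one | C=CC(C)=O | starting material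
3 | 2-methyl-2-(3-oxobutyl)cyclopentane-1,3-dione | CC(=O)CCC1(C)C(=O)CCC1=O | intermediate
4 | (3aS,7aS)-3a-hydroxy-7a-methylhexahydro-1H-indene-1,5(4H)-dione (not isolated) | O=C1CC[C@]2(O)CC(=O)CC[C@]12C | intermediate
5 | (7aS)-7a-methyl-2,3,7,7a-tetrahydro-1H-indene-1,5(6H)-dione | O=C1CCC2=CC(=O)CC[C@]12C | intermediate
6 | vinylmagnesium bromide | C=C[Mg]Br | starting material
7 | (1R,7aS)-1-ethenyl-1-hydroxy-7a-methyl-1,2,3,6,7,7a-hexahydro-5H-inden-5-one | C=C[C@]1(O)CCC2=CC(=O)CC[C@]12C | intermediate
8 | (4aR,5R)-4a,5-dimethyl-4,4a,7,8-tetrahydronaphthalene-2,6(3H,5H)-dione | O=C1CCC2=CC(=O)CC[C@]2(C)[C@H]1C | intermediate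
9 | dilithium 3α-alkoxide / C8 enolate of the trans-decalin (not isolated) | [Li]O[C@@H]1CC[C@H]2C=C(O[Li])CC[C@]2(C)[C@H]1C | intermediate
10 | 3α,8-bis(triethylsilyloxy)-11,12,13-trinor-10αH-eremophil-8-ene | CC[Si](CC)(CC)O[C@@H]1CC[C@H]2C=C(O[Si](CC)(CC)CC)CC[C@]2(C)[C@H]1C | intermediate
11 | 8α,9α-epoxide of 10 (not isolated) | CC[Si](CC)(CC)O[C@@H]1CC[C@H]2[C@@H]3O[C@]3(O[Si](CC)(CC)CC)CC[C@]2(C)[C@H]1C | intermediate
12 | 3α,9α-bis(triethylsilyloxy)-11,12,13-trinor-10αH-eremophilan-8-one | CC[Si](CC)(CC)O[C@@H]1CC[C@H]2[C@H](O[Si](CC)(CC)CC)C(=O)CC[C@]2(C)[C@H]1C | intermediate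
13 | acetone | CC(C)=O | starting material
14 | C7–C8 lithium enolate of 12 (not isolated) | CC[Si](CC)(CC)O[C@@H]1CC[C@H]2[C@H](O[Si](CC)(CC)CC)C(O[Li])=CC[C@]2(C)[C@H]1C | intermediate
15 | 11-hydroxy-3α,9α-bis(triethylsilyloxy)-10αH-eremophilan-8-one (7α side chain) | CC[Si](CC)(CC)O[C@@H]1CC[C@H]2[C@H](O[Si](CC)(CC)CC)C(=O)[C@H](C(C)(C)O)C[C@]2(C)[C@H]1C | intermediate
16 | (3R,4R,5R,9S,10R)-3α,9α-dihydroxy-10αH-eremophil-7(11)-en-8-one | O[C@@H]1CC[C@H]2[C@H](O)C(=O)C(=C(C)C)C[C@]2(C)[C@H]1C | intermediate
17 | hept-1-yne | CCCCCC#C | starting material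
18 | (E)-hept-1-enyl(diisobutyl)alane (not isolated) | CCCCC/C=C/[Al](CC(C)C)CC(C)C | intermediate
19 | (E)-1-iodohept-1-ene | CCCCC/C=C/I | intermediate
20 | ethynylmagnesium bromide | C#C[Mg]Br | starting material
21 | ethynylzinc bromide (not isolated) | C#C[Zn]Br | intermediate
22 | (E)-non-3-en-1-yne | CCCCC/C=C/C#C | intermediate
23 | (1E,3E)-2-methylnona-1,3-dienyl(dimethyl)alane (not isolated) | CCCCC/C=C/C(C)=C/[Al](C)C | intermediate
24 | (1E,3E)-1-iodo-2-methylnona-1,3-diene | CCCCC/C=C/C(C)=C/I | intermediate
25 | acrylic acid | C=CC(=O)O | starting material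
26 | (2E,4E,6E)-5-methyldodeca-2,4,6-trienoic acid | CCCCC/C=C/C(C)=C/C=C/C(=O)O | intermediate
27 | mixed anhydride of 26 with 2,4,6-trichlorobenzoic acid (not isolated) | CCCCC/C=C/C(C)=C/C=C/C(=O)OC(=O)c1c(Cl)cc(Cl)cc1Cl | intermediate
28 | CNP0211657.1 | CCCCC/C=C/C(C)=C/C=C/C(=O)O[C@@H]1CC[C@H]2[C@H](O)C(=O)C(=C(C)C)C[C@]2(C)[C@H]1C | target

## Step count
- Total steps: 13.
- Longest linear sequence: 9 (steps 1–8, then 13).
- Steps 9–12 form the side branch.

## The three steps most likely to fail

**Step 3 (saturated ketone versus enone).** The Grignard reagent may also attack the enone carbonyl. The fallback sets out from 5 and masks the enone first. Ethane-1,2-dithiol with p-TsOH in AcOH reacts selectively at the conjugated carbonyl to give the 5-(ethane-1,2-diyl dithioketal) of the hydrindenedione F1. Vinylmagnesium bromide 6 then has only the cyclopentanone left and gives the 1α-vinyl-1β-hydroxy dithioketal F2. MeI/CaCO3 in aqueous MeCN removes the dithiolane, and the route is rejoined at 7.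

**Step 4 (the proposed new ring enlargement).** Epoxide closure, C2 migration or enone reduction could all compete with the desired shift. The fallback uses known selenium-based ring enlargement and sets out from 5.
- 1-(Methylseleno)ethyllithium, made from 1,1-bis(methylseleno)ethane and n-BuLi in THF at −78 °C, adds to the cyclopentanone.
- This gives the β-hydroxy selenide (1S,7aS)-1-hydroxy-7a-methyl-1-[1-(methylselanyl)ethyl]-hexahydroinden-5-one F3, a mixture at the selenium-bearing carbon.
- TlOEt in CHCl3 converts selenium into a selenonium leaving group through dichlorocarbene and triggers the semipinacol shift.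
- In this reaction class the more substituted α-carbon migrates, so the route is rejoined at 8 without passing through 7.

**Step 13 (C3–OH versus C9–OH).** Mono-acylation may not be selective enough. The fallback sets out from 16 and 26 and acylates both hydroxyls, using 2.5 equiv of 26 under the same Yamaguchi activation at rt, to give the 3,9-bis(trienoate) F4. Brief treatment with K2CO3 in MeOH at 0 °C then cleaves only the α-acyloxy ketone ester at C9, which is activated by the neighbouring carbonyl through hemiketal-assisted methanolysis. The hindered conjugated C3 ester survives, and the route is rejoined at 28.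

## Further compounds
F1 | step 3 | (7aS)-7a-methyl-hydrindenedione 5-(ethane-1,2-diyl dithioketal) | O=C1CCC2=CC3(SCCS3)CC[C@]12C
F2 | step 3 | (1R,7aS)-1-ethenyl-1-hydroxy-7a-methyl-hydrinden-5-one ethane-1,2-diyl dithioketal | C=C[C@]1(O)CCC2=CC3(SCCS3)CC[C@]12C
F3 | step 4 | (1S,7aS)-1-hydroxy-7a-methyl-1-[1-(methylselanyl)ethyl]-1,2,3,6,7,7a-hexahydro-5H-inden-5-one | C[Se]C(C)[C@]1(O)CCC2=CC(=O)CC[C@]12C
F4 | step 13 | 8-oxo-10αH-eremophil-7(11)-ene-3α,9α-diyl bis[(2E,4E,6E)-5-methyldodeca-2,4,6-trienoate] | CCCCC/C=C/C(C)=C/C=C/C(=O)O[C@@H]1CC[C@H]2[C@H](OC(=O)/C=C/C=C(C)/C=C/CCCCC)C(=O)C(=C(C)C)C[C@]2(C)[C@H]1C
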